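**Plan**

Numbering: benzofuran numbering, ring 1 with benzo ring A unprimed (styryl-bearing unit), ring 2 with benzo ring B primed (catechol-bearing unit).
Retrosynthesis: the eight O–CH3 bonds are cut first, then C2–C3 of ring 1, then C3–C6' (aryllithium plus aldehyde), then C2'–C3' of ring 2, the C3'–aryl bond (Grignard plus aldehyde) and the stilbene aryl–CH bond (Heck).
Enabling feature: C3 is a methine bonded to two aryl carbons (C3a of ring A, C6' of ring B) and C2 is an O1-bound benzylic CH bearing the 4-oxygenated phenyl ring, so C3 can be a diaryl carbene and C2–H its 1,5-related benzylic ether C–H bond; C3'/C2' of ring 2 repeat this pattern.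
Forward: ring 2 is closed first on a bromoarene; C6' is lithiated and joined to the stilbene-bearing ring A aldehyde; oxidation, hydrazone formation while an ortho OH still assists, and 4-methoxybenzylation follow; ring 1 is then closed and the methyl ethers removed.
Stereochemistry: C3' and C3 come from the two enantiomers of Rh2(PTAD)4; C2' and C2 are equilibrated by acid to the trans (thermodynamic) configuration through the benzylic cation; the E alkene comes from the Heck reaction.

Key step: step 12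

Assumption: Rh2(R-PTAD)4 (dirhodium tetrakis[(R)-2-(1-adamantyl)-2-phthalimidoacetate]) is taken to give the 3R ring and its enantiomer the 3S ring, and the insertion is taken to give the 2,3-cis isomer first, both by analogy with simpler 2-benzyloxybenzophenone-derived carbenes; if step 6 shows the opposite facial sense the two catalyst enantiomers are exchanged, and if trans forms directly the acid treatment is only a safeguard.

**Route**

Step 1
Reactants: 1 4-bromo-2,6-dimethoxybenzaldehyde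
Product: 2 4-bromo-2-hydroxy-6-methoxybenzaldehyde
Conditions: BCl3 (1.1 equiv), CH2Cl2, −78 → 0 °C; then H2O
Reagents that add atoms: none
Why: Chelation-directed Lewis acid demethylation, in which BCl3 bridges the aldehyde oxygen and one ortho methoxy oxygen so that exactly one of the two equivalent methyl ethers is cleaved and the resulting aryloxyboron chelate shields the second.

Step 2
Reactants: 2 4-bromo-2-hydroxy-6-methoxybenzaldehyde; 3 1-bromo-3,5-dimethoxybenzene
Product: 5 rac-5-bromo-2-[(3,5-dimethoxyphenyl)(hydroxy)methyl]-3-methoxyphenol, via 3,5-dimethoxyphenylmagnesium bromide 4 (not isolated)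
Conditions: 3, Mg, THF, 65 °C; then 2 (0.45 equiv), THF, 0 → 23 °C; aq NH4Cl
Reagents that add atoms: none
Why: Grignard addition in which the first equivalent of 4 deprotonates the phenol and the second adds to the magnesium-chelated aldehyde, the aryl bromide of 2 being inert to an arylmagnesium halide; the carbinol centre is racemic and is removed in step 3.

Step 3
Reactants: 5 rac-5-bromo-2-[(3,5-dimethoxyphenyl)(hydroxy)methyl]-3-methoxyphenol
Product: 6 (4-bromo-2-hydroxy-6-methoxyphenyl)(3,5-dimethoxyphenyl)methanone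
Conditions: activated MnO2 (excess), CH2Cl2, 23 °C
Reagents that add atoms: none
Why: Benzylic alcohol oxidation on the MnO2 surface should take the doubly benzylic carbinol to the diaryl ketone, whose hydrogen bond to the free phenol protects the phenol from further oxidation.

Step 4
Reactants: 6 (4-bromo-2-hydroxy-6-methoxyphenyl)(3,5-dimethoxyphenyl)methanone
Product: 7 5-bromo-2-[(3,5-dimethoxyphenyl)(hydrazinylidene)methyl]-3-methoxyphenol
Conditions: N2H4·H2O (10 equiv), EtOH, 80 °C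
Reagents that add atoms: hydrazine monohydrate, NN.O
Why: Hydrazone condensation placed at this stage because the OH···O=C hydrogen bond holds ring B coplanar with the carbonyl and leaves both faces open to hydrazine, whereas the later 2,6-dialkoxy ketone would be shielded on both faces; excess hydrazine suppresses azine formation.

Step 5
Reactants: 7 5-bromo-2-[(3,5-dimethoxyphenyl)(hydrazinylidene)methyl]-3-methoxyphenol; 8 3,4-dimethoxybenzyl chloride
Product: 9 hydrazone of {4-bromo-2-[(3,4-dimethoxyphenyl)methoxy]-6-methoxyphenyl}(3,5-dimethoxyphenyl)methanone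
Conditions: 8 (1.05 equiv), K2CO3, DMF, 23 °C
Reagents that add atoms: none
Why: Williamson ether synthesis in which the phenoxide is far more nucleophilic than the conjugated, neutral hydrazone NH2, so one equivalent of the benzylic chloride should alkylate oxygen only.

Step 6
Reactants: 9 hydrazone of {4-bromo-2-[(3,4-dimethoxyphenyl)methoxy]-6-methoxyphenyl}(3,5-dimethoxyphenyl)methanone
Product: 12 (2S,3S)-6-bromo-2-(3,4-dimethoxyphenyl)-3-(3,5-dimethoxyphenyl)-4-methoxy-2,3-dihydro-1-benzofuran, via diaryldiazomethane 10 (not isolated), via 2,3-cis-dihydrobenzofuran 11 (not isolated)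
Conditions: MnO2, CH2Cl2, 0 °C, filtration; Rh2(S-PTAD)4 (1 mol %), CH2Cl2, 0 °C; then CF3CO2H, 0 °C
Reagents that add atoms: none
Why: Hydrazone dehydrogenation followed by dirhodium-catalysed intramolecular 1,5 C–H insertion of the donor–donor carbene into the benzylic OCH2 group, the divalent rhodium catalyst setting C3 as S, after which CF3CO2H equilibrates C2 through the 3,4-dimethoxybenzylic cation to the more stable trans isomer without touching C3.

Step 7
Reactants: 2 4-bromo-2-hydroxy-6-methoxybenzaldehyde; 13 4-methoxystyrene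
Product: 14 2-hydroxy-6-methoxy-4-[(E)-2-(4-methoxyphenyl)ethenyl]benzaldehyde
Conditions: Pd(OAc)2 (5 mol %), P(o-tol)3 (10 mol %), Et3N, DMF, 100 °C
Reagents that add atoms: none
Why: Mizoroki–Heck reaction in which zerovalent palladium adds to the aryl bromide activated by the para formyl group, and syn insertion at the terminal alkene carbon followed by syn β-hydride elimination gives the E stilbene.

Step 8
Reactants: 12 (2S,3S)-6-bromo-2-(3,4-dimethoxyphenyl)-3-(3,5-dimethoxyphenyl)-4-methoxy-2,3-dihydro-1-benzofuran; 14 2-hydroxy-6-methoxy-4-[(E)-2-(4-methoxyphenyl)ethenyl]benzaldehyde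
Product: 17 2-{hydroxy[(2S,3S)-2-(3,4-dimethoxyphenyl)-3-(3,5-dimethoxyphenyl)-4-methoxy-2,3-dihydro-1-benzofuran-6-yl]methyl}-3-methoxy-5-[(E)-2-(4-methoxyphenyl)ethenyl]phenol (both carbinol epimers), via aryllithium 15 (not isolated), via sodium phenoxide 16 (not isolated)
Conditions: 12 (1.2 equiv), n-BuLi, THF, −78 °C; 14, NaH (1.0 equiv), THF, 0 °C; combine, −78 → 0 °C; aq NH4Cl
Reagents that add atoms: none
Why: Bromine–lithium exchange at −78 °C outruns deprotonation at C3 and gives the C6 aryllithium, which undergoes 1,2-addition to the aldehyde of the pre-formed phenoxide, forming the C3–C6' bond of the target; the carbinol centre is uncontrolled and is erased in step 9.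

Step 9
Reactants: 17 2-{hydroxy[(2S,3S)-2-(3,4-dimethoxyphenyl)-3-(3,5-dimethoxyphenyl)-4-methoxy-2,3-dihydro-1-benzofuran-6-yl]methyl}-3-methoxy-5-[(E)-2-(4-methoxyphenyl)ethenyl]phenol
Product: 18 {2-hydroxy-6-methoxy-4-[(E)-2-(4-methoxyphenyl)ethenyl]phenyl}[(2S,3S)-2-(3,4-dimethoxyphenyl)-3-(3,5-dimethoxyphenyl)-4-methoxy-2,3-dihydro-1-benzofuran-6-yl]methanone
Conditions: activated MnO2 (excess), CH2Cl2, 23 °C
Reagents that add atoms: none
Why: Benzylic alcohol oxidation with MnO2, rehearsed in step 3, which is neutral and should leave the stilbene, the phenol and the trans-dihydrobenzofuran untouched.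

Step 10
Reactants: 18 {2-hydroxy-6-methoxy-4-[(E)-2-(4-methoxyphenyl)ethenyl]phenyl}[(2S,3S)-2-(3,4-dimethoxyphenyl)-3-(3,5-dimethoxyphenyl)-4-methoxy-2,3-dihydro-1-benzofuran-6-yl]methanone
Product: 19 hydrazone of 18
Conditions: N2H4·H2O (10 equiv), degassed EtOH, argon, 80 °C
Reagents that add atoms: hydrazine monohydrate, NN.O
Why: Hydrazone condensation assisted, as in step 4, by the hydrogen bond that keeps ring A coplanar with the carbonyl; oxygen is excluded so that no diimide forms to reduce the stilbene.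

Step 11
Reactants: 19 hydrazone of 18; 20 4-methoxybenzyl chloride
Product: 21 hydrazone of {2-methoxy-6-[(4-methoxyphenyl)methoxy]-4-[(E)-2-(4-methoxyphenyl)ethenyl]phenyl}[(2S,3S)-2-(3,4-dimethoxyphenyl)-3-(3,5-dimethoxyphenyl)-4-methoxy-2,3-dihydro-1-benzofuran-6-yl]methanone
Conditions: 20 (1.05 equiv), K2CO3, DMF, 23 °C
Reagents that add atoms: none
Why: Williamson ether synthesis, rehearsed in step 5, in which the phenoxide outcompetes the hydrazone NH2 for one equivalent of the benzylic chloride and installs the CH2 group that becomes C2.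

Step 12
Reactants: 21 hydrazone of {2-methoxy-6-[(4-methoxyphenyl)methoxy]-4-[(E)-2-(4-methoxyphenyl)ethenyl]phenyl}[(2S,3S)-2-(3,4-dimethoxyphenyl)-3-(3,5-dimethoxyphenyl)-4-methoxy-2,3-dihydro-1-benzofuran-6-yl]methanone
Product: 24 (2R,3R)-3-[(2S,3S)-2-(3,4-dimethoxyphenyl)-3-(3,5-dimethoxyphenyl)-4-methoxy-2,3-dihydro-1-benzofuran-6-yl]-4-methoxy-2-(4-methoxyphenyl)-6-[(E)-2-(4-methoxyphenyl)ethenyl]-2,3-dihydro-1-benzofuran, via diaryldiazomethane 22 (not isolated), via 2,3-cis octamethyl ether 23 (not isolated)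
Conditions: MnO2, CH2Cl2, 0 °C, filtration; Rh2(R-PTAD)4 (1 mol %), CH2Cl2 (high dilution), 0 °C; then CF3CO2H, 0 °C
Reagents that add atoms: none
Why: MnO2 dehydrogenates the hydrazone to diaryldiazomethane 22, which loses N2 at the divalent rhodium centre of Rh2(R-PTAD)4 to give a donor–donor carbene at the future C3, and this carbene takes a hydride-like hydrogen from the OCH2 group and forms the C2–C3 bond in one asynchronous event. The closest known reaction is the dirhodium-catalysed enantioselective intramolecular C–H insertion of diaryl carbenes made from hydrazones of 2-benzyloxybenzophenones, which gives 2,3-diaryl-2,3-dihydrobenzofurans. Ring 1 closes as a five-membered ring by 1,5 C–H insertion, the carbene carbon C3 reaching C2 across C3a, C7a and O1. C3 is set by the chiral carboxylate pocket of the catalyst (R-PTAD ligand for 3R), the stereocentres of ring 2 being too remote to override it; C2 is formed cis to C3 and is then brought to the trans 2R configuration by CF3CO2H through reversible C2–O1 ionisation to the 4-methoxybenzylic cation, which leaves C3 untouched. The step needs insertion into the benzylic OCH2 group in preference to the methyl C–H bonds of the C4 methoxy group on the other flank and to the stilbene alkene; the benzylic C–H bond is made hydridic by both the ether oxygen and the 4-methoxyphenyl ring, and the weakly electrophilic donor–donor carbene at high dilution should not cyclopropanate the alkene.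

Step 13
Reactants: 24 (2R,3R)-3-[(2S,3S)-2-(3,4-dimethoxyphenyl)-3-(3,5-dimethoxyphenyl)-4-methoxy-2,3-dihydro-1-benzofuran-6-yl]-4-methoxy-2-(4-methoxyphenyl)-6-[(E)-2-(4-methoxyphenyl)ethenyl]-2,3-dihydro-1-benzofuran
Product: 25 (2R,3R)-3-[(2S,3S)-2-(3,4-dihydroxyphenyl)-3-(3,5-dihydroxyphenyl)-4-hydroxy-2,3-dihydro-1-benzofuran-6-yl]-2-(4-hydroxyphenyl)-6-[(E)-2-(4-hydroxyphenyl)ethenyl]-2,3-dihydro-1-benzofuran-4-ol
Conditions: BBr3 (excess), CH2Cl2, −78 → 23 °C; then H2O
Reagents that add atoms: none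
Why: Lewis acid ether cleavage in which BBr3 binds each aryl methyl ether and bromide removes the methyl group by SN2 attack; any ionisation at C2 or C2' is reversible and returns to the trans rings, so the four stereocentres and the E alkene should be kept, as is usual for permethylated dihydrobenzofuran stilbenoids.

**Compound list**

1 | 4-bromo-2,6-dimethoxybenzaldehyde | COc1cc(Br)cc(OC)c1C=O | starting material
2 | 4-bromo-2-hydroxy-6-methoxybenzaldehyde | COc1cc(Br)cc(O)c1C=O | intermediate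
3 | 1-bromo-3,5-dimethoxybenzene | COc1cc(Br)cc(OC)c1 | starting material
4 | 3,5-dimethoxyphenylmagnesium bromide (formed in the flask) | COc1cc(OC)cc([Mg]Br)c1 | intermediate
5 | rac-5-bromo-2-[(3,5-dimethoxyphenyl)(hydroxy)methyl]-3-methoxyphenol | COc1cc(Br)cc(O)c1C(O)c1cc(OC)cc(OC)c1 | intermediate
6 | (4-bromo-2-hydroxy-6-methoxyphenyl)(3,5-dimethoxyphenyl)methanone | COc1cc(Br)cc(O)c1C(=O)c1cc(OC)cc(OC)c1 | intermediate
7 | 5-bromo-2-[(3,5-dimethoxyphenyl)(hydrazinylidene)methyl]-3-methoxyphenol (hydrazone of 6, C=N geometry immaterial) | COc1cc(Br)cc(O)c1C(=NN)c1cc(OC)cc(OC)c1 | intermediate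
8 | 3,4-dimethoxybenzyl chloride | COc1ccc(CCl)cc1OC | starting material
9 | hydrazone of {4-bromo-2-[(3,4-dimethoxyphenyl)methoxy]-6-methoxyphenyl}(3,5-dimethoxyphenyl)methanone | COc1cc(Br)cc(OCc2ccc(OC)c(OC)c2)c1C(=NN)c1cc(OC)cc(OC)c1 | intermediate
10 | diaryldiazomethane from 9 (formed in the flask) | COc1cc(Br)cc(OCc2ccc(OC)c(OC)c2)c1C(=[N+]=[N-])c1cc(OC)cc(OC)c1 | intermediate
11 | (2R,3S)-6-bromo-2-(3,4-dimethoxyphenyl)-3-(3,5-dimethoxyphenyl)-4-methoxy-2,3-dihydro-1-benzofuran (2,3-cis, formed in the flask) | Brc1cc(OC)c2c(c1)O[C@@H](c1ccc(OC)c(OC)c1)[C@H]2c1cc(OC)cc(OC)c1 | intermediate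
12 | (2S,3S)-6-bromo-2-(3,4-dimethoxyphenyl)-3-(3,5-dimethoxyphenyl)-4-methoxy-2,3-dihydro-1-benzofuran (2,3-trans) | Brc1cc(OC)c2c(c1)O[C@H](c1ccc(OC)c(OC)c1)[C@H]2c1cc(OC)cc(OC)c1 | intermediate
13 | 4-methoxystyrene | C=Cc1ccc(OC)cc1 | starting material
14 | 2-hydroxy-6-methoxy-4-[(E)-2-(4-methoxyphenyl)ethenyl]benzaldehyde | COc1ccc(/C=C/c2cc(O)c(C=O)c(OC)c2)cc1 | intermediate
15 | 6-lithio derivative of 12 (bromine replaced by lithium, formed in the flask) | [Li]c1cc(OC)c2c(c1)O[C@H](c1ccc(OC)c(OC)c1)[C@H]2c1cc(OC)cc(OC)c1 | intermediate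
16 | sodium phenoxide of 14 (formed in the flask) | [Na+].COc1ccc(/C=C/c2cc([O-])c(C=O)c(OC)c2)cc1 | intermediate
17 | 2-{hydroxy[(2S,3S)-2-(3,4-dimethoxyphenyl)-3-(3,5-dimethoxyphenyl)-4-methoxy-2,3-dihydro-1-benzofuran-6-yl]methyl}-3-methoxy-5-[(E)-2-(4-methoxyphenyl)ethenyl]phenol (both carbinol epimers) | COc1ccc(/C=C/c2cc(O)c(C(O)c3cc(OC)c4c(c3)O[C@H](c3ccc(OC)c(OC)c3)[C@H]4c3cc(OC)cc(OC)c3)c(OC)c2)cc1 | intermediate
18 | {2-hydroxy-6-methoxy-4-[(E)-2-(4-methoxyphenyl)ethenyl]phenyl}[(2S,3S)-2-(3,4-dimethoxyphenyl)-3-(3,5-dimethoxyphenyl)-4-methoxy-2,3-dihydro-1-benzofuran-6-yl]methanone | COc1ccc(/C=C/c2cc(O)c(C(=O)c3cc(OC)c4c(c3)O[C@H](c3ccc(OC)c(OC)c3)[C@H]4c3cc(OC)cc(OC)c3)c(OC)c2)cc1 | intermediate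
19 | hydrazone of 18 (C=N geometry immaterial) | COc1ccc(/C=C/c2cc(O)c(C(=NN)c3cc(OC)c4c(c3)O[C@H](c3ccc(OC)c(OC)c3)[C@H]4c3cc(OC)cc(OC)c3)c(OC)c2)cc1 | intermediate
20 | 4-methoxybenzyl chloride | COc1ccc(CCl)cc1 | starting material
21 | hydrazone of {2-methoxy-6-[(4-methoxyphenyl)methoxy]-4-[(E)-2-(4-methoxyphenyl)ethenyl]phenyl}[(2S,3S)-2-(3,4-dimethoxyphenyl)-3-(3,5-dimethoxyphenyl)-4-methoxy-2,3-dihydro-1-benzofuran-6-yl]methanone | COc1ccc(/C=C/c2cc(OC)c(C(=NN)c3cc(OC)c4c(c3)O[C@H](c3ccc(OC)c(OC)c3)[C@H]4c3cc(OC)cc(OC)c3)c(OCc3ccc(OC)cc3)c2)cc1 | intermediate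
22 | diaryldiazomethane from 21 (formed in the flask) | COc1ccc(/C=C/c2cc(OC)c(C(=[N+]=[N-])c3cc(OC)c4c(c3)O[C@H](c3ccc(OC)c(OC)c3)[C@H]4c3cc(OC)cc(OC)c3)c(OCc3ccc(OC)cc3)c2)cc1 | intermediate
23 | (2S,3R)-epimer of 24 at C2 (ring 1 cis, ring 2 2S,3S trans, formed in the flask) | COc1ccc(/C=C/c2cc(OC)c3c(c2)O[C@H](c2ccc(OC)cc2)[C@@H]3c2cc(OC)c3c(c2)O[C@H](c2ccc(OC)c(OC)c2)[C@H]3c2cc(OC)cc(OC)c2)cc1 | intermediate
24 | (2R,3R)-3-[(2S,3S)-2-(3,4-dimethoxyphenyl)-3-(3,5-dimethoxyphenyl)-4-methoxy-2,3-dihydro-1-benzofuran-6-yl]-4-methoxy-2-(4-methoxyphenyl)-6-[(E)-2-(4-methoxyphenyl)ethenyl]-2,3-dihydro-1-benzofuran (octa-O-methyl ether of 25) | COc1ccc(/C=C/c2cc(OC)c3c(c2)O[C@@H](c2ccc(OC)cc2)[C@@H]3c2cc(OC)c3c(c2)O[C@H](c2ccc(OC)c(OC)c2)[C@H]3c2cc(OC)cc(OC)c2)cc1 | intermediate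
25 | (2R,3R)-3-[(2S,3S)-2-(3,4-dihydroxyphenyl)-3-(3,5-dihydroxyphenyl)-4-hydroxy-2,3-dihydro-1-benzofuran-6-yl]-2-(4-hydroxyphenyl)-6-[(E)-2-(4-hydroxyphenyl)ethenyl]-2,3-dihydro-1-benzofuran-4-ol | Oc1ccc(/C=C/c2cc(O)c3c(c2)O[C@@H](c2ccc(O)cc2)[C@@H]3c2cc(O)c3c(c2)O[C@H](c2ccc(O)c(O)c2)[C@H]3c2cc(O)cc(O)c2)cc1 | target

**Step count and risks**

Total steps: 13. Longest linear sequence: 12 steps (1 to 25 through steps 1–6 and 8–13; step 7 is the side branch).

The final BBr3 step is standard practice for this compound class and is ranked below the three steps that follow.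

Step 12. The hindered carbene may be diverted (azine formation when insertion is slow, intermolecular reaction with the stilbene), and the acid used for the cis-to-trans equilibration may protonate the 4-methoxystilbene and start oligomerisation. The fallback sets out from 2 and 12, carries bromine in place of the styryl group through the ring closure and returns at 24. Phenol 2 is deprotonated with NaH to sodium 5-bromo-2-formyl-3-methoxyphenoxide F1. Aryllithium 15, made from 12 as in step 8, is added at −78 °C, where addition to the aldehyde should outrun aryl–aryl bromine–lithium exchange, to give the bromo diol F2. MnO2 gives the bromo hydroxy ketone F3, hydrazine hydrate the hydroxy hydrazone F4, and 20 with K2CO3 the 4-methoxybenzyl ether hydrazone F5. MnO2 then gives the diazo compound F6, Rh2(R-PTAD)4 the cis bromo dihydrobenzofuran F7 and CF3CO2H the trans bromo bis(dihydrobenzofuran) F8. A Heck reaction of F8 with 13 (Pd(OAc)2, P(o-tol)3, Et3N, DMF, 100 °C) gives 24.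

Step 11. Alkylation at the hydrazone nitrogen, or loss of hydrazine to an azine under the basic conditions, may compete with O-alkylation. The fallback sets out from 18 and returns at 21. Ketone 18 is alkylated first with 20 (K2CO3, DMF) to the 4-methoxybenzyl ether ketone F9. The now hindered carbonyl is condensed with 1,2-bis(tert-butyldimethylsilyl)hydrazine under Sc(OTf)3 catalysis to the N-silyl hydrazone F10. Fluoride (n-Bu4NF, THF, 0 °C) then releases 21.

Step 8. Proton transfer to the aryllithium from residual phenol, and slow addition to the electron-rich phenoxide aldehyde, may leave reduced arene and unreacted aldehyde. The fallback sets out from 14 and returns at 17. Phenol 14 is silylated (i-Pr3SiCl, imidazole, DMF) to the triisopropylsilyl ether F11. Aryllithium 15 is added at −78 °C to give the silyl-protected carbinol F12. n-Bu4NF removes the silyl group, also after any migration to the carbinol oxygen, and gives 17.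

**Further compounds**

F1 | step 12 | sodium 5-bromo-2-formyl-3-methoxyphenoxide | [Na+].COc1cc(Br)cc([O-])c1C=O
F2 | step 12 | 5-bromo-2-{hydroxy[(2S,3S)-2-(3,4-dimethoxyphenyl)-3-(3,5-dimethoxyphenyl)-4-methoxy-2,3-dihydro-1-benzofuran-6-yl]methyl}-3-methoxyphenol (both carbinol epimers) | COc1cc(Br)cc(O)c1C(O)c1cc(OC)c2c(c1)O[C@H](c1ccc(OC)c(OC)c1)[C@H]2c1cc(OC)cc(OC)c1
F3 | step 12 | (4-bromo-2-hydroxy-6-methoxyphenyl)[(2S,3S)-2-(3,4-dimethoxyphenyl)-3-(3,5-dimethoxyphenyl)-4-methoxy-2,3-dihydro-1-benzofuran-6-yl]methanone | COc1cc(Br)cc(O)c1C(=O)c1cc(OC)c2c(c1)O[C@H](c1ccc(OC)c(OC)c1)[C@H]2c1cc(OC)cc(OC)c1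
F4 | step 12 | hydrazone of F3 | COc1cc(Br)cc(O)c1C(=NN)c1cc(OC)c2c(c1)O[C@H](c1ccc(OC)c(OC)c1)[C@H]2c1cc(OC)cc(OC)c1
F5 | step 12 | O-(4-methoxybenzyl) ether of F4 | COc1ccc(COc2cc(Br)cc(OC)c2C(=NN)c2cc(OC)c3c(c2)O[C@H](c2ccc(OC)c(OC)c2)[C@H]3c2cc(OC)cc(OC)c2)cc1
F6 | step 12 | diaryldiazomethane from F5 | COc1ccc(COc2cc(Br)cc(OC)c2C(=[N+]=[N-])c2cc(OC)c3c(c2)O[C@H](c2ccc(OC)c(OC)c2)[C@H]3c2cc(OC)cc(OC)c2)cc1
F7 | step 12 | (2S,3R)-6-bromo-3-[(2S,3S)-2-(3,4-dimethoxyphenyl)-3-(3,5-dimethoxyphenyl)-4-methoxy-2,3-dihydro-1-benzofuran-6-yl]-4-methoxy-2-(4-methoxyphenyl)-2,3-dihydro-1-benzofuran (ring 1 cis) | Brc1cc(OC)c2c(c1)O[C@H](c1ccc(OC)cc1)[C@@H]2c1cc(OC)c2c(c1)O[C@H](c1ccc(OC)c(OC)c1)[C@H]2c1cc(OC)cc(OC)c1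
F8 | step 12 | (2R,3R)-6-bromo-3-[(2S,3S)-2-(3,4-dimethoxyphenyl)-3-(3,5-dimethoxyphenyl)-4-methoxy-2,3-dihydro-1-benzofuran-6-yl]-4-methoxy-2-(4-methoxyphenyl)-2,3-dihydro-1-benzofuran (ring 1 trans) | Brc1cc(OC)c2c(c1)O[C@@H](c1ccc(OC)cc1)[C@@H]2c1cc(OC)c2c(c1)O[C@H](c1ccc(OC)c(OC)c1)[C@H]2c1cc(OC)cc(OC)c1
F9 | step 11 | {2-methoxy-6-[(4-methoxyphenyl)methoxy]-4-[(E)-2-(4-methoxyphenyl)ethenyl]phenyl}[(2S,3S)-2-(3,4-dimethoxyphenyl)-3-(3,5-dimethoxyphenyl)-4-methoxy-2,3-dihydro-1-benzofuran-6-yl]methanone | COc1ccc(/C=C/c2cc(OC)c(C(=O)c3cc(OC)c4c(c3)O[C@H](c3ccc(OC)c(OC)c3)[C@H]4c3cc(OC)cc(OC)c3)c(OCc3ccc(OC)cc3)c2)cc1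
F10 | step 11 | N-(tert-butyldimethylsilyl)hydrazone of F9 | COc1ccc(/C=C/c2cc(OC)c(C(=NN[Si](C)(C)C(C)(C)C)c3cc(OC)c4c(c3)O[C@H](c3ccc(OC)c(OC)c3)[C@H]4c3cc(OC)cc(OC)c3)c(OCc3ccc(OC)cc3)c2)cc1
F11 | step 8 | 2-methoxy-4-[(E)-2-(4-methoxyphenyl)ethenyl]-6-[(triisopropylsilyl)oxy]benzaldehyde | COc1ccc(/C=C/c2cc(O[Si](C(C)C)(C(C)C)C(C)C)c(C=O)c(OC)c2)cc1
F12 | step 8 | O-triisopropylsilyl ether of 17 at the phenol (both carbinol epimers) | COc1ccc(/C=C/c2cc(O[Si](C(C)C)(C(C)C)C(C)C)c(C(O)c3cc(OC)c4c(c3)O[C@H](c3ccc(OC)c(OC)c3)[C@H]4c3cc(OC)cc(OC)c3)c(OC)c2)cc1
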